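**Plan**

- Enabling feature: the target is a twofold-symmetric 3,3''-biflavanone with identical (2S,3R) halves. In each half, O1–C2 together with ring B is a 4-methoxybenzyl (PMB) ether of the ring A phenol, and C3 is the α-carbon of the C4 aryl ketone.
- Retrosynthesis: free the two 7-OH groups; cut C3–C3'' into two molecules of one (2S)-flavanone (oxidative union of two enolate carbons of like polarity); cut C2–C3 of ring C back to an α-diazoketone whose ortho OCH2Ar ether supplies C2 and ring B.
- Forward: ring A is bought as an acetophenone; double PMB etherification, deacylative diazo transfer, closure of ring C by carbene C–H insertion, joining of the halves at C3–C3'', hydrogenolysis.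
- Stereochemistry: C2 is set by a chiral dirhodium catalyst in the ring closure. C3 and C3'' are set together in the dimerisation by substrate control (new bond trans to the C2 aryl group). Because both halves are 2S, only the twofold-symmetric isomer can form; residual minor enantiomer is drained into a separable meso-type diastereomer.

Key step: step 4

Assumption: 2',4'-dihydroxy-6'-methoxyacetophenone is taken as commercially available, and the sense of induction of the dirhodium catalyst in step 4 is not predicted, so the ligand antipode that gives the 2S product is used.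

**Step 1**
Reactants: 1 2',4'-dihydroxy-6'-methoxyacetophenone; 2 4-methoxybenzyl chloride (2.3 equiv)
Product: 3 1-{2-methoxy-4,6-bis[(4-methoxybenzyl)oxy]phenyl}ethan-1-one
Conditions: K2CO3 (3 equiv), NaI (cat.), DMF, 70 °C
Reagents that add atoms: none
Why: Double Williamson etherification: the free 4'-phenoxide and, at 70 °C with iodide catalysis, the chelated 2'-phenoxide are both O-alkylated by the reactive benzylic chloride, so one reagent delivers the 7-O protecting group and the future C2/ring B unit; no stereocentre is formed.

**Step 2**
Reactants: 3 1-{2-methoxy-4,6-bis[(4-methoxybenzyl)oxy]phenyl}ethan-1-one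
Product: 4 4,4,4-trifluoro-1-{2-methoxy-4,6-bis[(4-methoxybenzyl)oxy]phenyl}butane-1,3-dione
Conditions: LiN(SiMe3)2 (1.1 equiv), THF, −78 °C; then CF3CO2CH2CF3 (1.2 equiv), −78 °C; cold dilute aq. HCl work-up, crude 4 used directly
Reagents that add atoms: 2,2,2-trifluoroethyl trifluoroacetate, O=C(OCC(F)(F)F)C(F)(F)F
Why: Crossed Claisen condensation of the kinetic lithium enolate of the methyl ketone with the activated trifluoroacetate installs the trifluoroacetyl activating group needed for diazo transfer; no stereocentre is formed.

**Step 3**
Reactants: 4 4,4,4-trifluoro-1-{2-methoxy-4,6-bis[(4-methoxybenzyl)oxy]phenyl}butane-1,3-dione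
Product: 5 2-diazo-1-{2-methoxy-4,6-bis[(4-methoxybenzyl)oxy]phenyl}ethan-1-one
Conditions: CH3SO2N3 (1.5 equiv), Et3N (1.5 equiv), H2O (1 equiv), MeCN, rt
Reagents that add atoms: methanesulfonyl azide, CS(=O)(=O)N=[N+]=[N-]
Why: Deacylative (Regitz-type) diazo transfer: the 1,3-diketone enolate adds to the sulfonyl azide and the adduct fragments with loss of the trifluoroacetyl group as its sulfonamide, leaving the terminal α-diazoketone without touching the PMB ethers.

**Step 4**
Reactants: 5 2-diazo-1-{2-methoxy-4,6-bis[(4-methoxybenzyl)oxy]phenyl}ethan-1-one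
Product: 6 (2S)-5-methoxy-7-[(4-methoxybenzyl)oxy]-2-(4-methoxyphenyl)chroman-4-one
Conditions: Rh2(PTTL)4 (dirhodium tetrakis[N-phthaloyl-tert-leucinate], 1 mol %, enantiomer as required for the 2S product), CH2Cl2, −20 to 0 °C, slow addition of 5
Reagents that add atoms: none
Why: The dirhodium tetracarboxylate expels N2 from 5 to give an electrophilic rhodium-bound acyl carbene at the future C3, which inserts through a concerted, asynchronous, hydride-transfer-like three-centre transition state into one of the two enantiotopic C–H bonds of the ortho OCH2Ar group (the future C2), forming the C2–C3 bond and releasing the catalyst. The closest known reaction type is the dirhodium-carboxylate-catalysed intramolecular C–H insertion of ortho-alkoxyaryl α-diazoketones next to the ether oxygen, which gives chroman-4-ones and is enantioselective with chiral carboxylate ligands. Ring C closes as a six-membered ring by 1,6-insertion through a six-membered chair-like transition state, the rigid aroyl–aryl ether backbone holding the OCH2 hydrogens within reach of the carbene carbon. C2 is the only new stereocentre and is set by the catalyst, whose chiral N-phthaloyl-tert-leucinate ligand wall distinguishes the pro-R from the pro-S benzylic hydrogen by turning the anisyl group away from the ligands. The step needs chemoselectivity for this C–H bond over insertion into the ortho OCH3 group, over oxonium ylide formation at the ether oxygen followed by Stevens 1,2-benzyl shift to a 2-benzylbenzofuran-3-one, over Büchner addition to the anisyl ring and over Wolff rearrangement. The substrate secures it because the C2–H bond is secondary and doubly activated (α to oxygen and p-methoxybenzylic, the most hydridic C–H in the molecule), the ether oxygen is a weakly nucleophilic vinylogous-ester oxygen whose ylide formation is reversible, and the primary OCH3 hydrogens are far less reactive.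

**Step 5**
Reactants: 6 (2S)-5-methoxy-7-[(4-methoxybenzyl)oxy]-2-(4-methoxyphenyl)chroman-4-one (two molecules)
Product: 8 (2S,3R,2''S,3''R)-5,5''-dimethoxy-7,7''-bis[(4-methoxybenzyl)oxy]-2,2''-bis(4-methoxyphenyl)-[3,3''-bichromane]-4,4''-dione, via flavanone lithium enolate 7 (not isolated)
Conditions: LiN(iPr)2 (1.05 equiv), THF, −78 °C; then CuCl2 (1.1 equiv), DMF, −78 to −20 °C
Reagents that add atoms: none
Why: Oxidative homocoupling of a ketone lithium enolate by CuCl2 joins the two like-polarised C3 carbons through the α-keto radical (cupric enolate); each C3 is attacked anti to its own C2 aryl group, so both new stereocentres are set trans (3R,3''R) by substrate control, two homochiral 2S halves can only give the twofold-symmetric isomer, and any cis C3 epimer should relax to the diequatorial trans,trans isomer by enolisation.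

**Step 6**
Reactants: 8 (2S,3R,2''S,3''R)-5,5''-dimethoxy-7,7''-bis[(4-methoxybenzyl)oxy]-2,2''-bis(4-methoxyphenyl)-[3,3''-bichromane]-4,4''-dione
Product: 9 4',4''',5,5''-tetramethylchamaejasmin
Conditions: H2 (1 atm), Pd/C (10 wt %), EtOAc–THF, rt, stopped at complete debenzylation
Reagents that add atoms: none
Why: Heterogeneous hydrogenolysis on zerovalent palladium cleaves the two primary aryl PMB ethers under neutral conditions, which should leave the hindered secondary in-ring C2–O1 benzylic bonds, the aryl ketones and all four stereocentres untouched (no base, hence no retro-oxa-Michael opening or C3 epimerisation).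

**Compound list**

1 | 2',4'-dihydroxy-6'-methoxyacetophenone, 1-(2,4-dihydroxy-6-methoxyphenyl)ethan-1-one | CC(=O)c1c(O)cc(O)cc1OC | starting material
2 | 4-methoxybenzyl chloride | COc1ccc(CCl)cc1 | starting material
3 | 1-{2-methoxy-4,6-bis[(4-methoxybenzyl)oxy]phenyl}ethan-1-one | CC(=O)c1c(OCc2ccc(OC)cc2)cc(OCc2ccc(OC)cc2)cc1OC | intermediate
4 | 4,4,4-trifluoro-1-{2-methoxy-4,6-bis[(4-methoxybenzyl)oxy]phenyl}butane-1,3-dione | O=C(CC(=O)C(F)(F)F)c1c(OCc2ccc(OC)cc2)cc(OCc2ccc(OC)cc2)cc1OC | intermediate
5 | 2-diazo-1-{2-methoxy-4,6-bis[(4-methoxybenzyl)oxy]phenyl}ethan-1-one | [N-]=[N+]=CC(=O)c1c(OCc2ccc(OC)cc2)cc(OCc2ccc(OC)cc2)cc1OC | intermediate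
6 | (2S)-5-methoxy-7-[(4-methoxybenzyl)oxy]-2-(4-methoxyphenyl)chroman-4-one | COc1ccc([C@H]2Oc3cc(OCc4ccc(OC)cc4)cc(OC)c3C(=O)C2)cc1 | intermediate
7 | lithium enolate of 6, lithium (2S)-5-methoxy-7-[(4-methoxybenzyl)oxy]-2-(4-methoxyphenyl)-2H-chromen-4-olate | COc1ccc([C@H]2Oc3cc(OCc4ccc(OC)cc4)cc(OC)c3C(O[Li])=C2)cc1 | intermediate
8 | (2S,3R,2''S,3''R)-5,5''-dimethoxy-7,7''-bis[(4-methoxybenzyl)oxy]-2,2''-bis(4-methoxyphenyl)-[3,3''-bichromane]-4,4''-dione | COc1ccc([C@H]2Oc3cc(OCc4ccc(OC)cc4)cc(OC)c3C(=O)[C@@H]2[C@H]2C(=O)c3c(OC)cc(OCc4ccc(OC)cc4)cc3O[C@@H]2c2ccc(OC)cc2)cc1 | intermediate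
9 | 4',4''',5,5''-tetramethylchamaejasmin, (2S,3R,2''S,3''R)-7,7''-dihydroxy-5,5''-dimethoxy-2,2''-bis(4-methoxyphenyl)-[3,3''-bichromane]-4,4''-dione | COc1ccc([C@H]2Oc3cc(O)cc(OC)c3C(=O)[C@@H]2[C@H]2C(=O)c3c(OC)cc(O)cc3O[C@@H]2c2ccc(OC)cc2)cc1 | target

**Totals**

Total step count: 6. Longest linear sequence: 6 steps (from 1).

**Steps most likely to fail**

1. Step 4. The rhodium carbene may be diverted into oxonium ylide formation at the ether oxygen with 1,2-benzyl migration, or the catalyst may discriminate poorly between the two enantiotopic benzylic hydrogens. The fallback gives up the C–H insertion for known asymmetric conjugate arylation; it sets out from 1 and comes back at 6. Selective Williamson alkylation of the non-chelated 4'-OH of 1 with one equivalent of 2 (K2CO3, acetone, reflux) should give 1-{2-hydroxy-6-methoxy-4-[(4-methoxybenzyl)oxy]phenyl}ethan-1-one F1. Condensation with N,N-dimethylformamide dimethyl acetal (toluene, 90 °C) should give the enaminone (E)-3-(dimethylamino)-1-{2-hydroxy-6-methoxy-4-[(4-methoxybenzyl)oxy]phenyl}prop-2-en-1-one F2. Warming in acetic acid should close it by addition–elimination to 5-methoxy-7-[(4-methoxybenzyl)oxy]-4H-chromen-4-one F3. Enantioselective 1,4-addition of 4-methoxyphenylboronic acid (Pd(OCOCF3)2, t-BuPyOx ligand of the antipode that gives 2S, NH4PF6, H2O, ClCH2CH2Cl, 60 °C) should then give 6.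

2. Step 5. Dehydrogenation of the enolate or C3 radical toward the flavone, or E1cB opening of ring C, may outrun the bimolecular union of two hindered secondary carbons. The fallback makes the coupling intramolecular on a temporary silicon tether; it sets out from 6 and comes back at 8. Deprotonation of 6 with LiN(iPr)2 (THF, −78 °C) and trapping with Me2SiCl2 (0.5 equiv) should give the tethered bis-enol ether dimethylbis{[(2S)-5-methoxy-7-[(4-methoxybenzyl)oxy]-2-(4-methoxyphenyl)-2H-chromen-4-yl]oxy}silane F4. One-electron oxidation with (NH4)2Ce(NO3)6 and NaHCO3 in MeCN–EtCN at −10 °C should form C3–C3'' through a seven-membered transition state and release the tether on work-up to give 8; the enol ether should be oxidised well before the aryl PMB ethers at this temperature.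

3. Step 6. Over-reduction (hydrogenolytic opening of the in-ring C2–O1 benzylic bonds) or slow, incomplete cleavage of a poorly soluble substrate may occur. The fallback replaces hydrogenolysis by acidolysis; it sets out from 8 and comes back at 9. Treatment with CF3CO2H (10 vol %) and anisole as cation scavenger in CH2Cl2 at 0 °C should ionise the primary PMB ethers, while the in-ring C2–O1 bond, whose oxygen is a weakly basic vinylogous-ester oxygen, should stay closed at this temperature; no new compound is made (F0).

**Further compounds**

F1 | step 4 | 1-{2-hydroxy-6-methoxy-4-[(4-methoxybenzyl)oxy]phenyl}ethan-1-one | CC(=O)c1c(O)cc(OCc2ccc(OC)cc2)cc1OC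
F2 | step 4 | (E)-3-(dimethylamino)-1-{2-hydroxy-6-methoxy-4-[(4-methoxybenzyl)oxy]phenyl}prop-2-en-1-one | CN(C)/C=C/C(=O)c1c(O)cc(OCc2ccc(OC)cc2)cc1OC
F3 | step 4 | 5-methoxy-7-[(4-methoxybenzyl)oxy]-4H-chromen-4-one | O=c1ccoc2cc(OCc3ccc(OC)cc3)cc(OC)c12
F4 | step 5 | dimethylbis{[(2S)-5-methoxy-7-[(4-methoxybenzyl)oxy]-2-(4-methoxyphenyl)-2H-chromen-4-yl]oxy}silane | COc1ccc([C@H]2Oc3cc(OCc4ccc(OC)cc4)cc(OC)c3C(O[Si](C)(C)OC3=C[C@@H](c4ccc(OC)cc4)Oc4cc(OCc5ccc(OC)cc5)cc(OC)c34)=C2)cc1
F0 | step 6 | none | none
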